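**Plan**

- Retrosynthesis: pyran ring F of the lower unit (O1', C2', C3', C4', C4a', C8a') carries a trans-vicinal diol on the adjacent carbons C3' and C4'. Cutting C3'–C4' turns both carbinol carbons into aldehyde carbons (an aryl CHO on ring D, an α-aryloxy CHO on C2'), and this is what lets a reductive carbonyl–carbonyl coupling close the ring.
- Further cuts: the O1'–C2' ether bond (ring D phenol + cinnamyl carbonate carrying ring E), then the C4–C6' interflavan bond (ring D aryl bromide + (2S)-flavanone), then the C2–aryl bond (chromone + ring B boronic acid).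
- Forward order: rings A/C (chromone), ring B, ring D onto C4 (aryl addition, dehydration, hydroboration, C3 inversion), ring E by O-allylation of the ring D phenol, ring F last by pinacol cyclisation, then global debenzylation.
- Stereochemistry: C2 from ligand-controlled Pd conjugate arylation. C3 and C4 from syn hydroboration anti to the C2 aryl, with C3 then inverted by oxidation and LiBH(s-Bu)3 reduction to the all-cis array. C2' from ligand-controlled Ir allylic etherification. C3' and C4' from the key step under control of C2'.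
- Ring letters: A, B, C are the benzo, catechol and pyran rings of the upper unit; D, E, F are the same rings of the lower unit (primed locants).

Key step: step 19

Remark: (R)-t-BuPyOx (step 3) and the (Sa,S,S)-phosphoramidite (step 16) are assigned by analogy with cyclic enones and cinnamyl carbonates; if a first run shows the opposite sense, the antipodal ligand is used and nothing else changes.
Remark: boronic acid 5 is taken as a catalogue compound, like 1, 7 and 21.

**Route**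

Step 1
Reactants: 1 1-(2,3,4-trihydroxyphenyl)ethanone
Product: 2 1-[3,4-bis(benzyloxy)-2-hydroxyphenyl]ethanone
Conditions: BnBr (2.1 equiv), K2CO3 (2.2 equiv), DMF, rt
Reagents that add atoms: benzyl bromide, BrCc1ccccc1
Why: Williamson etherification; the 2-OH is hydrogen-bonded to the acetyl oxygen and is the weakest nucleophile, so two equivalents of bromide should benzylate O3 and O4 only.

Step 2
Reactants: 2 1-[3,4-bis(benzyloxy)-2-hydroxyphenyl]ethanone
Product: 4 7,8-bis(benzyloxy)-4H-chromen-4-one, via enaminone 3 (not isolated)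
Conditions: Me2NCH(OMe)2, PhMe, 100 °C; evaporate; 2 M HCl, CH2Cl2, 40 °C
Reagents that add atoms: N,N-dimethylformamide dimethyl acetal, COC(OC)N(C)C
Why: condensation of the methyl ketone with the amide acetal, then acid-promoted cyclisation of the 2-hydroxyaryl enaminone with loss of Me2NH, is the standard chromone synthesis.

Step 3
Reactants: 4 7,8-bis(benzyloxy)-4H-chromen-4-one; 5 [3,4-bis(benzyloxy)phenyl]boronic acid
Product: 6 (2S)-7,8-bis(benzyloxy)-2-[3,4-bis(benzyloxy)phenyl]chroman-4-one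
Conditions: Pd(OCOCF3)2 (5 mol %), (R)-t-BuPyOx (6 mol %), NH4PF6 (30 mol %), H2O (5 equiv), ClCH2CH2Cl, 60 °C
Reagents that add atoms: none
Why: Pd-catalysed asymmetric conjugate addition of an arylboronic acid to a chromone; the pyridine–oxazoline ligand fixes the face on which aryl–Pd inserts into C2=C3 and so sets C2 (S), and the neutral medium avoids retro-oxa-Michael racemisation of the flavanone.

Step 4
Reactants: 7 2,3,4-trihydroxybenzaldehyde
Product: 8 3,4-bis(benzyloxy)-2-hydroxybenzaldehyde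
Conditions: BnBr (2.1 equiv), K2CO3 (2.2 equiv), DMF, rt
Reagents that add atoms: benzyl bromide, BrCc1ccccc1
Why: Williamson etherification; as in step 1 the chelated 2-OH should stay free.

Step 5
Reactants: 8 3,4-bis(benzyloxy)-2-hydroxybenzaldehyde
Product: 9 3,4-bis(benzyloxy)-5-bromo-2-hydroxybenzaldehyde
Conditions: NBS (1.05 equiv), MeCN, 0 °C to rt
Reagents that add atoms: N-bromosuccinimide, O=C1CCC(=O)N1Br
Why: electrophilic aromatic bromination goes para to the free phenol, at C5, the only ring position activated by two oxygens and not deactivated by the formyl group.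

Step 6
Reactants: 9 3,4-bis(benzyloxy)-5-bromo-2-hydroxybenzaldehyde
Product: 10 2,3-bis(benzyloxy)-4-bromo-6-(hydroxymethyl)phenol
Conditions: NaBH4, THF–MeOH, 0 °C
Reagents that add atoms: none
Why: NaBH4 reduction of the aldehyde; aryl bromide and benzyl ethers are inert.

Step 7
Reactants: 10 2,3-bis(benzyloxy)-4-bromo-6-(hydroxymethyl)phenol
Product: 11 7,8-bis(benzyloxy)-6-bromo-2,2-dimethyl-4H-1,3-benzodioxine
Conditions: Me2C(OMe)2, PPTS (cat.), acetone, rt
Reagents that add atoms: 2,2-dimethoxypropane, COC(C)(C)OC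
Why: acid-catalysed acetal exchange closes the six-membered 1,3-benzodioxin, one group that masks both the phenol and the benzylic alcohol and tolerates n-BuLi, BH3, oxidant and hydride.

Step 8
Reactants: 11 7,8-bis(benzyloxy)-6-bromo-2,2-dimethyl-4H-1,3-benzodioxine; 6 (2S)-7,8-bis(benzyloxy)-2-[3,4-bis(benzyloxy)phenyl]chroman-4-one
Product: 15 (2S)-4-(benzodioxin-6-yl)-2-aryl-2H-chromene (full name in the list), via aryllithium 12 (not isolated), via arylcerium dichloride 13 (not isolated), via tertiary carbinol 14 (not isolated)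
Conditions: 11, n-BuLi, THF, −78 °C; anhydrous CeCl3, −78 °C; 6, −78 to −40 °C; aq NH4Cl; crude carbinol, Burgess reagent, PhMe, 50 °C, dark
Reagents that add atoms: none
Why: bromine–lithium exchange and transmetalation give a weakly basic arylcerium that should add 1,2 to the flavanone carbonyl instead of enolising it, and Burgess dehydration of the doubly benzylic carbinol can only give the C3=C4 alkene, so the C4–C6' bond forms with defined regiochemistry and C2 is untouched.

Step 9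
Reactants: 15 (2S)-4-(benzodioxin-6-yl)-2-aryl-2H-chromene
Product: 17 (2R,3S,4S)-4-(benzodioxin-6-yl)flavan-3-ol with 2,3-trans-3,4-trans geometry, via alkylborane 16 (not isolated)
Conditions: BH3·THF (3 equiv), THF, 0 °C to rt; then NaOH, H2O2, 0 °C
Reagents that add atoms: hydrogen peroxide, OO
Why: hydroboration–oxidation; boron goes to C3 (away from the diaryl-substituted C4) on the face opposite the C2 aryl and H adds syn to C4, which sets C3 (OH trans to the C2 aryl) and C4 (ring D cis to the C2 aryl), as in the known conversion of flav-3-enes into 2,3-trans-flavan-3-ols.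

Step 10
Reactants: 17 (2R,3S,4S)-4-(benzodioxin-6-yl)flavan-3-ol
Product: 18 (2R,4S)-4-(benzodioxin-6-yl)flavan-3-one with the two aryl groups cis
Conditions: Dess–Martin periodinane, NaHCO3, CH2Cl2, 0 °C to rt
Reagents that add atoms: none
Why: Dess–Martin oxidation under bicarbonate buffer is neutral and cold, so the enolisable centres C2 and C4 (both aryl groups equatorial, the stable arrangement) should keep their configuration.

Step 11
Reactants: 18 (2R,4S)-4-(benzodioxin-6-yl)flavan-3-one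
Product: 19 (2R,3R,4S)-4-(benzodioxin-6-yl)flavan-3-ol with all-cis geometry
Conditions: LiBH(s-Bu)3, THF, −78 °C; aq NH4Cl
Reagents that add atoms: none
Why: bulky-hydride reduction of a flavan-3-one; the hydride enters from the face opposite the two cis aryl groups and gives the axial alcohol, inverting C3 to the all-cis array, the same oxidation–reduction that turns 2,3-trans- into 2,3-cis-flavan-3-ols.

Step 12
Reactants: 19 (2R,3R,4S)-4-(benzodioxin-6-yl)flavan-3-ol, all-cis
Product: 20 (2R,3R,4S)-4-[2,3-bis(benzyloxy)-4-hydroxy-5-(hydroxymethyl)phenyl]flavan-3-ol, all-cis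
Conditions: AcOH–H2O–THF (3:1:1), 45 °C
Reagents that add atoms: none
Why: acid hydrolysis of the isopropylidene acetal; weak aqueous acid is chosen so that the electron-rich 2-hydroxybenzyl alcohol is not ionised to a quinone methide.

Step 13
Reactants: 21 3,4-bis(benzyloxy)benzaldehyde
Product: 22 ethyl (E)-3-[3,4-bis(benzyloxy)phenyl]prop-2-enoate
Conditions: Ph3P=CHCO2Et, PhMe, 80 °C
Reagents that add atoms: ethyl (triphenylphosphoranylidene)acetate, CCOC(=O)C=P(c1ccccc1)(c1ccccc1)c1ccccc1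
Why: Wittig olefination with a stabilised ylide gives the (E)-cinnamate.

Step 14
Reactants: 22 ethyl (E)-3-[3,4-bis(benzyloxy)phenyl]prop-2-enoate
Product: 23 (E)-3-[3,4-bis(benzyloxy)phenyl]prop-2-en-1-ol
Conditions: i-Bu2AlH (2.2 equiv), CH2Cl2, −78 °C; aq potassium sodium tartrate
Reagents that add atoms: none
Why: i-Bu2AlH 1,2-reduction of the unsaturated ester gives the allylic alcohol.

Step 15
Reactants: 23 (E)-3-[3,4-bis(benzyloxy)phenyl]prop-2-en-1-ol
Product: 24 (E)-3-[3,4-bis(benzyloxy)phenyl]allyl methyl carbonate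
Conditions: ClCO2Me, pyridine, CH2Cl2, 0 °C
Reagents that add atoms: methyl chloroformate, COC(=O)Cl
Why: O-acylation with a chloroformate installs the carbonate leaving group for allyl–metal formation.

Step 16
Reactants: 20 all-cis flavan-3-ol with free ring D phenol and CH2OH; 24 (E)-3-[3,4-bis(benzyloxy)phenyl]allyl methyl carbonate
Product: 25 branched (S)-1-arylallyl ether of the ring D phenol (full name in the list)
Conditions: [Ir(cod)Cl]2 (2.5 mol %), (Sa,S,S)-O,O'-(1,1'-binaphthyl-2,2'-diyl) N,N-bis(1-phenylethyl)phosphoramidite (5 mol %, pre-activated with n-PrNH2), K3PO4 (1.0 equiv), 24 (1.5 equiv), THF, rt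
Reagents that add atoms: none
Why: Ir-catalysed asymmetric allylic etherification; the cyclometalated Ir–phosphoramidite ionises the linear carbonate and the phenoxide (the only oxygen K3PO4 deprotonates) attacks the aryl-bearing allyl terminus anti to the metal, giving the branched ether with C2' set (S) by the ligand, independent of the remote centres.

Step 17
Reactants: 25 branched allyl ether with ring D CH2OH
Product: 26 branched allyl ether with ring D CHO
Conditions: MnO2 (activated, 15 equiv), CH2Cl2, rt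
Reagents that add atoms: none
Why: MnO2 oxidises only the benzylic primary alcohol, leaving the hindered secondary 3-OH and the allyl ether alone.

Step 18
Reactants: 26 branched allyl ether with ring D CHO
Product: 28 dialdehyde (aryl CHO on ring D and α-aryloxy CHO on C2'), via ozonide 27 (not isolated)
Conditions: O3, CH2Cl2, −78 °C (Sudan Red 7B end point); PPh3, −78 to 0 °C; rapid filtration through deactivated silica, used at once
Reagents that add atoms: ozone, [O-][O+]=O
Why: ozonolysis with reductive work-up cleaves the only C=C bond (terminal alkenes react far faster than the alkoxyarenes, hence the dye end point), and the cold, neutral PPh3 reduction should deliver the α-aryloxy aldehyde without enolising C2'.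

Step 19
Reactants: 28 dialdehyde
Product: 30 octa-O-benzyl dimer with free 3-OH and 3',4'-trans diol, via bis(trimethylsilyl) ether 29 (not isolated)
Conditions: divided cell, Pb cathode, Pt anode, 0.1 M Et4NOTs in DMF (pre-electrolysed), Me3SiCl (6 equiv), 28 at 5 mM, potential held at the aryl aldehyde wave, 2.2 F/mol, −20 °C; then K2CO3, MeOH, 0 °C
Reagents that add atoms: none
Why: One-electron reduction of the aryl aldehyde (the more easily reduced carbonyl) with O-silylation gives a benzylic silyloxy radical at C4' that adds to the carbon of the neighbouring α-aryloxy aldehyde, and a second electron plus silylation of the new alkoxide completes an intramolecular pinacol coupling; the closest known reaction type is the electroreductive or SmI2-mediated pinacol cyclisation of dialdehydes to cyclic 1,2-diols. Ring F closes in a 6-exo-trig mode, C4' attacking C3' with the C3' oxygen left outside the ring. C3' is controlled by the existing C2' centre: in the half-chair transition state the C2' aryl is pseudo-equatorial and the aldehyde is attacked on the face that puts its oxygen pseudo-axial, cis to the aryl. C4' is controlled by the relation of the two oxygens: with no metal to bridge them and both silylated, they stay antiperiplanar, and a pseudo-axial C4' oxygen also avoids peri strain with H5', so the trans-diaxial diol should result. The step needs 2',3'-cis-3',4'-trans selectivity and retention of the labile C2' centre; the equatorial aryl with unchelated anti oxygens should secure the first, and Me3SiCl as oxyanion trap (no alkoxide or electrogenerated base accumulates) together with high dilution should secure the second.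

Step 20
Reactants: 30 octa-O-benzyl dimer
Product: 31 target CNP0143773.1
Conditions: H2 (1 atm), Pd(OH)2 on carbon, THF–MeOH (1:1), rt; filter under Ar
Reagents that add atoms: none
Why: hydrogenolysis of the eight benzyl ethers over Pd(OH)2 on carbon in neutral solvent, stopped at the calculated uptake so that the benzylic C4'–OH and C2–O1 bonds are not cleaved.

**Compound list**

1 | 1-(2,3,4-trihydroxyphenyl)ethanone | CC(=O)c1ccc(O)c(O)c1O | starting material
2 | 1-[3,4-bis(benzyloxy)-2-hydroxyphenyl]ethanone | CC(=O)c1ccc(OCc2ccccc2)c(OCc3ccccc3)c1O | intermediate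
3 | (E)-1-[3,4-bis(benzyloxy)-2-hydroxyphenyl]-3-(dimethylamino)prop-2-en-1-one | CN(C)/C=C/C(=O)c1ccc(OCc2ccccc2)c(OCc3ccccc3)c1O | intermediate
4 | 7,8-bis(benzyloxy)-4H-chromen-4-one | O=c1ccoc2c1ccc(OCc3ccccc3)c2OCc4ccccc4 | intermediate
5 | [3,4-bis(benzyloxy)phenyl]boronic acid | OB(O)c1ccc(OCc2ccccc2)c(OCc3ccccc3)c1 | starting material
6 | (2S)-7,8-bis(benzyloxy)-2-[3,4-bis(benzyloxy)phenyl]chroman-4-one | O(Cc9ccccc9)c1ccc([C@H]2Oc3c(ccc(OCc9ccccc9)c3OCc9ccccc9)C(=O)C2)cc1OCc9ccccc9 | intermediate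
7 | 2,3,4-trihydroxybenzaldehyde | O=Cc1ccc(O)c(O)c1O | starting material
8 | 3,4-bis(benzyloxy)-2-hydroxybenzaldehyde | O=Cc1ccc(OCc2ccccc2)c(OCc3ccccc3)c1O | intermediate
9 | 3,4-bis(benzyloxy)-5-bromo-2-hydroxybenzaldehyde | O=Cc1cc(Br)c(OCc2ccccc2)c(OCc3ccccc3)c1O | intermediate
10 | 2,3-bis(benzyloxy)-4-bromo-6-(hydroxymethyl)phenol | OCc1cc(Br)c(OCc2ccccc2)c(OCc3ccccc3)c1O | intermediate
11 | 7,8-bis(benzyloxy)-6-bromo-2,2-dimethyl-4H-1,3-benzodioxine | CC1(C)OCc2cc(Br)c(OCc3ccccc3)c(OCc4ccccc4)c2O1 | intermediate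
12 | [7,8-bis(benzyloxy)-2,2-dimethyl-4H-1,3-benzodioxin-6-yl]lithium | [Li]c1cc2COC(C)(C)Oc2c(OCc3ccccc3)c1OCc4ccccc4 | intermediate
13 | [7,8-bis(benzyloxy)-2,2-dimethyl-4H-1,3-benzodioxin-6-yl]cerium dichloride | Cl[Ce](Cl)c1cc2COC(C)(C)Oc2c(OCc3ccccc3)c1OCc4ccccc4 | intermediate
14 | (2S)-7,8-bis(benzyloxy)-2-[3,4-bis(benzyloxy)phenyl]-4-[7,8-bis(benzyloxy)-2,2-dimethyl-4H-1,3-benzodioxin-6-yl]chroman-4-ol (both C4 epimers) | O(Cc9ccccc9)c1ccc([C@H]2Oc3c(ccc(OCc9ccccc9)c3OCc9ccccc9)C(O)(c3cc4COC(C)(C)Oc4c(OCc9ccccc9)c3OCc9ccccc9)C2)cc1OCc9ccccc9 | intermediate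
15 | (2S)-7,8-bis(benzyloxy)-2-[3,4-bis(benzyloxy)phenyl]-4-[7,8-bis(benzyloxy)-2,2-dimethyl-4H-1,3-benzodioxin-6-yl]-2H-chromene | O(Cc9ccccc9)c1ccc([C@H]2Oc3c(ccc(OCc9ccccc9)c3OCc9ccccc9)C(c3cc4COC(C)(C)Oc4c(OCc9ccccc9)c3OCc9ccccc9)=C2)cc1OCc9ccccc9 | intermediate
16 | C3 borane of 15: BH2 on C3 trans to the C2 aryl, H4 cis to boron, ring D cis to the C2 aryl | O(Cc9ccccc9)c1ccc([C@H]2Oc3c(ccc(OCc9ccccc9)c3OCc9ccccc9)[C@@H](c3cc4COC(C)(C)Oc4c(OCc9ccccc9)c3OCc9ccccc9)[C@@H]2B)cc1OCc9ccccc9 | intermediate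
17 | (2R,3S,4S)-7,8-bis(benzyloxy)-2-[3,4-bis(benzyloxy)phenyl]-4-[7,8-bis(benzyloxy)-2,2-dimethyl-4H-1,3-benzodioxin-6-yl]chroman-3-ol (2,3-trans-3,4-trans; the two aryl groups cis) | O(Cc9ccccc9)c1ccc([C@H]2Oc3c(ccc(OCc9ccccc9)c3OCc9ccccc9)[C@@H](c3cc4COC(C)(C)Oc4c(OCc9ccccc9)c3OCc9ccccc9)[C@@H]2O)cc1OCc9ccccc9 | intermediate
18 | (2R,4S)-7,8-bis(benzyloxy)-2-[3,4-bis(benzyloxy)phenyl]-4-[7,8-bis(benzyloxy)-2,2-dimethyl-4H-1,3-benzodioxin-6-yl]chroman-3-one (aryl groups cis) | O(Cc9ccccc9)c1ccc([C@H]2Oc3c(ccc(OCc9ccccc9)c3OCc9ccccc9)[C@@H](c3cc4COC(C)(C)Oc4c(OCc9ccccc9)c3OCc9ccccc9)C2=O)cc1OCc9ccccc9 | intermediate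
19 | (2R,3R,4S)-7,8-bis(benzyloxy)-2-[3,4-bis(benzyloxy)phenyl]-4-[7,8-bis(benzyloxy)-2,2-dimethyl-4H-1,3-benzodioxin-6-yl]chroman-3-ol (all-cis) | O(Cc9ccccc9)c1ccc([C@H]2Oc3c(ccc(OCc9ccccc9)c3OCc9ccccc9)[C@@H](c3cc4COC(C)(C)Oc4c(OCc9ccccc9)c3OCc9ccccc9)[C@H]2O)cc1OCc9ccccc9 | intermediate
20 | (2R,3R,4S)-7,8-bis(benzyloxy)-2-[3,4-bis(benzyloxy)phenyl]-4-[2,3-bis(benzyloxy)-4-hydroxy-5-(hydroxymethyl)phenyl]chroman-3-ol (all-cis) | O(Cc9ccccc9)c1ccc([C@H]2Oc3c(ccc(OCc9ccccc9)c3OCc9ccccc9)[C@@H](c3cc(CO)c(O)c(OCc9ccccc9)c3OCc9ccccc9)[C@H]2O)cc1OCc9ccccc9 | intermediate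
21 | 3,4-bis(benzyloxy)benzaldehyde | O=Cc1ccc(OCc2ccccc2)c(OCc3ccccc3)c1 | starting material
22 | ethyl (E)-3-[3,4-bis(benzyloxy)phenyl]prop-2-enoate | CCOC(=O)/C=C/c1ccc(OCc2ccccc2)c(OCc3ccccc3)c1 | intermediate
23 | (E)-3-[3,4-bis(benzyloxy)phenyl]prop-2-en-1-ol | OC/C=C/c1ccc(OCc2ccccc2)c(OCc3ccccc3)c1 | intermediate
24 | (E)-3-[3,4-bis(benzyloxy)phenyl]allyl methyl carbonate | COC(=O)OC/C=C/c1ccc(OCc2ccccc2)c(OCc3ccccc3)c1 | intermediate
25 | 20 with its ring D phenol etherified by (1S)-1-[3,4-bis(benzyloxy)phenyl]prop-2-en-1-yl; ring D CH2OH and 3-OH free | O(Cc9ccccc9)c1ccc([C@H]2Oc3c(ccc(OCc9ccccc9)c3OCc9ccccc9)[C@@H](c3cc(CO)c(c(OCc9ccccc9)c3OCc9ccccc9)O[C@H](c3ccc(OCc9ccccc9)c(OCc9ccccc9)c3)C=C)[C@H]2O)cc1OCc9ccccc9 | intermediate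
26 | 25 with ring D CH2OH oxidised to CHO | O(Cc9ccccc9)c1ccc([C@H]2Oc3c(ccc(OCc9ccccc9)c3OCc9ccccc9)[C@@H](c3cc(C=O)c(c(OCc9ccccc9)c3OCc9ccccc9)O[C@H](c3ccc(OCc9ccccc9)c(OCc9ccccc9)c3)C=C)[C@H]2O)cc1OCc9ccccc9 | intermediate
27 | 1,2,4-trioxolane (ozonide) of the vinyl group of 26, both epimers at the trioxolane carbon | O(Cc9ccccc9)c1ccc([C@H]2Oc3c(ccc(OCc9ccccc9)c3OCc9ccccc9)[C@@H](c3cc(C=O)c(c(OCc9ccccc9)c3OCc9ccccc9)O[C@H](c3ccc(OCc9ccccc9)c(OCc9ccccc9)c3)C4OCOO4)[C@H]2O)cc1OCc9ccccc9 | intermediate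
28 | dialdehyde: (2R,3R,4S)-all-cis flavan-3-ol whose C4 aryl is 2,3-bis(benzyloxy)-5-formyl-4-{[(1R)-1-[3,4-bis(benzyloxy)phenyl]-2-oxoethyl]oxy}phenyl | O(Cc9ccccc9)c1ccc([C@H]2Oc3c(ccc(OCc9ccccc9)c3OCc9ccccc9)[C@@H](c3cc(C=O)c(c(OCc9ccccc9)c3OCc9ccccc9)O[C@H](c3ccc(OCc9ccccc9)c(OCc9ccccc9)c3)C=O)[C@H]2O)cc1OCc9ccccc9 | intermediate
29 | 3',4'-bis(trimethylsilyl) ether of 30 | O(Cc9ccccc9)c1ccc([C@H]2Oc3c(ccc(OCc9ccccc9)c3OCc9ccccc9)[C@@H](c3cc4c(c(OCc9ccccc9)c3OCc9ccccc9)O[C@H](c3ccc(OCc9ccccc9)c(OCc9ccccc9)c3)[C@H](O[Si](C)(C)C)[C@H]4O[Si](C)(C)C)[C@H]2O)cc1OCc9ccccc9 | intermediate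
30 | octa-O-benzyl dimer: upper (2R,3R,4S) all-cis 4-arylflavan-3-ol linked C4 to C6' of the lower (2'R,3'R,4'S) 2,3-cis-3,4-trans flavan-3,4-diol; 3-OH, 3'-OH and 4'-OH free | O(Cc9ccccc9)c1ccc([C@H]2Oc3c(ccc(OCc9ccccc9)c3OCc9ccccc9)[C@@H](c3cc4c(c(OCc9ccccc9)c3OCc9ccccc9)O[C@H](c3ccc(OCc9ccccc9)c(OCc9ccccc9)c3)[C@H](O)[C@H]4O)[C@H]2O)cc1OCc9ccccc9 | intermediate
31 | (2R,3R,4R)-2-(3,4-dihydroxyphenyl)-4-[(2R,3R,4S)-2-(3,4-dihydroxyphenyl)-3,4,7,8-tetrahydroxychroman-6-yl]chroman-3,7,8-triol | Oc1ccc([C@H]2Oc3c(ccc(O)c3O)[C@@H](c3cc4c(c(O)c3O)O[C@H](c3ccc(O)c(O)c3)[C@H](O)[C@H]4O)[C@H]2O)cc1O | target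

**Totals and risks**

Total step count: 20. Longest linear sequence: 14 steps (7 to 31 through steps 4–12 and 16–20).

Steps most likely to fail:

1. Step 19. Three processes threaten it. The aldehyde may be attacked with its oxygen pseudo-equatorial (anti to the C2'–O1' bond), giving the 2',3'-trans diol. C2' may be lost by enolisation of the α-aryloxy aldehyde. Intermolecular coupling or over-reduction to the benzyl alcohol may compete.
 Fallback: ring F is built without any α-aryloxy aldehyde, setting out from 26 and returning at 30. Wittig methylenation of the aryl aldehyde (Ph3P=CH2, THF, 0 °C) gives the styrene F1. Ring-closing metathesis with the second-generation Grubbs catalyst (H2IMes)(PCy3)Cl2Ru=CHPh closes ring F as the (2'S)-flav-3'-ene F2. Hydroboration–oxidation gives the 2',3'-trans-3'-ol F3. Dess–Martin oxidation of both secondary alcohols gives the diketone F4. LiBH(s-Bu)3 restores the all-cis upper alcohol and sets the 2',3'-cis lower alcohol F5. DDQ in wet CH2Cl2 then oxidises the C4' methylene (para to the 7'-benzyloxy group), and water adds trans to the 3'-OH to give 30.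

2. Step 16. The phenoxide is 2,6-disubstituted and may react slowly. Reversible ionisation of the electron-rich branched ether by the catalyst may erode the branched-to-linear ratio and the configuration at C2'.
 Fallback: the O1'–C2' bond is made by Mitsunobu inversion, setting out from 20 (and 21) and returning at 28. MnO2 oxidation of 20 gives the salicylaldehyde F6. Separately, 21 is converted by (S)-selective hydroxynitrile-lyase catalysed HCN addition into the cyanohydrin F7, and Pinner methanolysis (HCl, MeOH, then water) gives methyl (S)-3,4-bis(benzyloxy)mandelate F8. Mitsunobu coupling of F6 with F8 (PPh3, DIAD, THF, 0 °C) proceeds with inversion to the (R)-α-aryloxy ester F9. i-Bu2AlH reduces ester and aryl aldehyde to the diol F10. TEMPO with PhI(OAc)2 oxidises the two primary alcohols (the hindered secondary 3-OH is spared) to dialdehyde 28.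

3. Step 8. The aryl metal may enolise the flavanone (opening ring C) instead of adding. Addition to the electron-rich, vinylogous-ester-like ketone may be slow. The 2H-chromene may racemise at C2 by electrocyclic ring opening if heated or exposed to light.
 Fallback: the C4–C6' bond is made by cross-coupling, setting out from 6 and 11 and returning at 15. Flavanone 6 is converted with Tf2O and 2,6-di-tert-butyl-4-methylpyridine (CH2Cl2, 0 °C) into the enol triflate F11. Bromide 11 is converted by n-BuLi and 2-isopropoxy-4,4,5,5-tetramethyl-1,3,2-dioxaborolane into the pinacol boronate F12. Suzuki–Miyaura coupling (Pd(PPh3)4, K3PO4, dioxane–H2O, 80 °C, dark) gives 15.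

**Further compounds**

F1 | step 19 | 26 with ring D CHO converted to vinyl | O(Cc9ccccc9)c1ccc([C@H]2Oc3c(ccc(OCc9ccccc9)c3OCc9ccccc9)[C@@H](c3cc(C=C)c(c(OCc9ccccc9)c3OCc9ccccc9)O[C@H](c3ccc(OCc9ccccc9)c(OCc9ccccc9)c3)C=C)[C@H]2O)cc1OCc9ccccc9
F2 | step 19 | octa-O-benzyl dimer with ring F as (2'S)-2H-chromene (C3'=C4') | O(Cc9ccccc9)c1ccc([C@H]2Oc3c(ccc(OCc9ccccc9)c3OCc9ccccc9)[C@@H](c3cc4c(c(OCc9ccccc9)c3OCc9ccccc9)O[C@H](c3ccc(OCc9ccccc9)c(OCc9ccccc9)c3)C=C4)[C@H]2O)cc1OCc9ccccc9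
F3 | step 19 | octa-O-benzyl dimer with 2',3'-trans-3'-ol and C4' methylene | O(Cc9ccccc9)c1ccc([C@H]2Oc3c(ccc(OCc9ccccc9)c3OCc9ccccc9)[C@@H](c3cc4c(c(OCc9ccccc9)c3OCc9ccccc9)O[C@H](c3ccc(OCc9ccccc9)c(OCc9ccccc9)c3)[C@@H](O)C4)[C@H]2O)cc1OCc9ccccc9
F4 | step 19 | 3,3'-diketone of F3 | O(Cc9ccccc9)c1ccc([C@H]2Oc3c(ccc(OCc9ccccc9)c3OCc9ccccc9)[C@@H](c3cc4c(c(OCc9ccccc9)c3OCc9ccccc9)O[C@H](c3ccc(OCc9ccccc9)c(OCc9ccccc9)c3)C(=O)C4)C2=O)cc1OCc9ccccc9
F5 | step 19 | octa-O-benzyl dimer with 2',3'-cis-3'-ol and C4' methylene (4'-deoxy-30) | O(Cc9ccccc9)c1ccc([C@H]2Oc3c(ccc(OCc9ccccc9)c3OCc9ccccc9)[C@@H](c3cc4c(c(OCc9ccccc9)c3OCc9ccccc9)O[C@H](c3ccc(OCc9ccccc9)c(OCc9ccccc9)c3)[C@H](O)C4)[C@H]2O)cc1OCc9ccccc9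
F6 | step 16 | 20 with ring D CH2OH oxidised to CHO (free phenol) | O(Cc9ccccc9)c1ccc([C@H]2Oc3c(ccc(OCc9ccccc9)c3OCc9ccccc9)[C@@H](c3cc(C=O)c(O)c(OCc9ccccc9)c3OCc9ccccc9)[C@H]2O)cc1OCc9ccccc9
F7 | step 16 | (S)-2-[3,4-bis(benzyloxy)phenyl]-2-hydroxyacetonitrile | O[C@@H](c1ccc(OCc2ccccc2)c(OCc3ccccc3)c1)C#N
F8 | step 16 | methyl (S)-2-[3,4-bis(benzyloxy)phenyl]-2-hydroxyacetate | O[C@@H](c1ccc(OCc2ccccc2)c(OCc3ccccc3)c1)C(=O)OC
F9 | step 16 | (R)-α-aryloxy methyl ester from F6 and F8 (ring D CHO retained) | O(Cc9ccccc9)c1ccc([C@H]2Oc3c(ccc(OCc9ccccc9)c3OCc9ccccc9)[C@@H](c3cc(C=O)c(c(OCc9ccccc9)c3OCc9ccccc9)O[C@H](c3ccc(OCc9ccccc9)c(OCc9ccccc9)c3)C(=O)OC)[C@H]2O)cc1OCc9ccccc9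
F10 | step 16 | diol from F9: ring D CH2OH and (R)-2-aryloxy-2-arylethanol | O(Cc9ccccc9)c1ccc([C@H]2Oc3c(ccc(OCc9ccccc9)c3OCc9ccccc9)[C@@H](c3cc(CO)c(c(OCc9ccccc9)c3OCc9ccccc9)O[C@H](c3ccc(OCc9ccccc9)c(OCc9ccccc9)c3)CO)[C@H]2O)cc1OCc9ccccc9
F11 | step 8 | (2S)-7,8-bis(benzyloxy)-2-[3,4-bis(benzyloxy)phenyl]-2H-chromen-4-yl trifluoromethanesulfonate | O(Cc9ccccc9)c1ccc([C@H]2Oc3c(ccc(OCc9ccccc9)c3OCc9ccccc9)C(OS(=O)(=O)C(F)(F)F)=C2)cc1OCc9ccccc9
F12 | step 8 | 7,8-bis(benzyloxy)-2,2-dimethyl-6-(4,4,5,5-tetramethyl-1,3,2-dioxaborolan-2-yl)-4H-1,3-benzodioxine | CC1(C)OCc2cc(B3OC(C)(C)C(C)(C)O3)c(OCc4ccccc4)c(OCc5ccccc5)c2O1
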